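The runs are simulated with constants of no real substance; the scatter is artificial.

At early times a closed flask holds all the starting material it was charged with, so a rate that follows starting material should be highest then. Grey, amber and green share one charge and one time and differ in temperature; two earlier runs stand beside them.

| setting | Tuesday's | Sunday's | grey | amber | green |
|---|---|---|---|---|---|
| starting material | 0.80 M | 0.40 M | 0.80 M | 0.80 M | 0.80 M |
| partner | 2.2 M | 1.6 M | 1.60 M | 1.60 M | 1.60 M |
| temperature | 40 °C | 70 °C | 95 °C | 45 °C | 70 °C |
| remark | run made earlier | run made earlier |  |  |  |
| time |  |  | 2.5 h | 2.5 h | 2.5 h |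

| run | time / h | target / % |
|---|---|---|
| Tuesday's | 3.00 | 4.5 |
| Tuesday's | 10.0 | 24.4 |
| Tuesday's | 20.0 | 45.3 |
| Tuesday's | 30.0 | 60.8 |
| Tuesday's | 40.0 | 71.3 |
| Sunday's | 1.50 | 59.3 |
| Sunday's | 3.00 | 80.8 |
| Sunday's | 5.00 | 86.5 |
| Sunday's | 6.00 | 87.7 |
| Sunday's | 8.00 | 87.9 |

(each reading ± 0.3 percentage points)

- the flask with the highest amount of target, in percent of the starting material charged ("all alike" if they lie within 1.5 percentage points) (grey / amber / green / all alike)
- final target, as a percentage of the starting material charged, in grey
- final target, as a percentage of the starting material charged, in amber
- final target, as a percentage of the starting material charged, in green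

- reactions considered so far: starting material <-> open intermediate; partner -> second intermediate; open intermediate + second intermediate -> target; open intermediate -> decomposed reagent

Tuesday's run seems to say the opposite: it gives 4.5% of target in its first 3.00 h, yet 20 percentage points in the next 7.00 h, a higher hourly rate. So take the logarithm of what is still unmade, per hour, in Tuesday's run:

early stretch: 0.0334 /h

late stretch: 0.0312 /h

whole stretch: 0.0323 /h

Meanwhile partner and second intermediate together, counted one for one with target, fall to 74.1% of the partner charge, a far bigger change than the constant shows. Tuesday's run therefore reads as first order in starting material, with partner absent from the slow step: the opening of starting material looks like the rate-limiting step. The slow start is a delay, since target needs both intermediates made first. Tuesday's line reaches the full charge at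

delay = 1.34 h

Sunday's approach to its plateau gives 0.929 /h. Scaling geometrically between the two temperatures gives amber's first-order constant:

0.0565 /h

My reckoning for amber, keeping Tuesday's delay, is 6.37%. Amber's time scale is far longer than the run.

The forecast gives grey 66%, amber 7%, green 73%, and green highest: “Green probably leads, narrowly.” Its amber figure lies a little above mine.

The flasks give grey 69.2%, amber 6.99% and green 74.1%, so green stands highest, 4.9 points above grey. starting material ⇌ open intermediate (K = 21.0, k = 0.0150 /min, Ea = 97.0 kJ/mol, ΔH = −36.0 kJ/mol); partner → second intermediate (k = 0.330 /min, Ea = 102 kJ/mol); open intermediate + second intermediate → target (k = 0.0460 /M/min, Ea = 65.0 kJ/mol); open intermediate → decomposed reagent (k = 0.00890 /min, Ea = 111 kJ/mol); (constants at 70 °C)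

Grey holds 30.8% of decomposed reagent at 2.50 h, green 11.3%. With the constant 0.0565 /h and the delay 1.34 h, amber at 25.0 h reckons to 73.7%, and amber there holds 72.7% of target.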